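## Analysis of the target

- Read from the SMILES, the target is a B-type procyanidin trimer of three flavan-3-ol (2-arylchroman-3-ol) units. A top (−)-epicatechin 3-O-gallate is bonded through C4 to C8 of a middle (−)-epicatechin 3-O-gallate, whose C4 is bonded to C6 of a bottom (+)-catechin with a free 3-OH.
- There are eight stereocentres: top (2R,3R,4R), middle (2R,3R,4S), bottom (2R,3S). In both upper units the 2-aryl and 3-O-galloyl groups are cis (both α) and the C4–aryl bond is trans to both (4β). The R/S change at C4 comes only from the priority change between an 8-linked and a 6-linked aryl group.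
- The six C2/C3 centres exist in the chiral pool. The two C4 diarylmethine centres, each next to an acylated carbinol, must be made.
- The two interflavan bonds differ in regiochemistry. C4→C8 uses the innately most nucleophilic position of a 5,7-dioxygenated ring A. C4→C6 uses the position between two oxygens, which is not the innate one.
- The middle unit is ambident, a nucleophile at C8 and an electrophile at C4. Without control of sequence and chain length the chemistry gives oligomer mixtures.
- Only two of the three secondary alcohols carry gallates, and they are the two hindered ones.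
- Sensitive features: eighteen phenolic OH groups (catechols and pyrogallols, air-sensitive in base), base-labile esters and C2 centres, and acid-labile doubly benzylic interflavan bonds. All protection must therefore leave in one mild reductive step.

## Retrosynthetic reasoning

**Deprotection.** Target 13 is traced back to the protected trimer 12, in which all eighteen phenols are benzyl ethers and C8 of the top and bottom units carries bromine. One hydrogenolysis removes both kinds of group. The bromines are traceless regiocontrol elements and add no deprotection step.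

**Key disconnection.** Both interflavan bonds of 12, C4(top)–C8(middle) and C4(middle)–C6(bottom), are cut in the same operation, giving three monomer-level fragments 6, 7 and 10.
- The cut is made here because each bond joins an electron-rich ring A to a benzylic C4 whose neighbour C3 carries a gallate trans to the new bond. This trans ester/aryl pattern is what neighbouring-group participation by an ester delivers, as in a 1,2-trans glycosylation.
- The gallates are therefore put on before the coupling and used as stereodirecting groups. As a consequence the bottom 3-OH never needs protection or differentiation.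
- The ambident middle unit is handled like a thioglycoside in an orthogonal one-pot glycosylation. Fragment 7 carries a sulfur leaving group at C4 that is inert to the hard boron Lewis acid used to ionize the oxygen leaving group of 6. It therefore reacts first as a C8 nucleophile, giving 11. A thiophilic silver salt then turns 11 into the C4 electrophile.
- Bromine at C8 of 6 stops the top unit from acting as a nucleophile. Bromine at C8 of 10 leaves C6 as the only free position of its ring A and enforces the 4→6 bond.
- The forward reaction has to form two C–C bonds and two stereocentres and keep two regiochemistries and the chain length under control.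

**Fragments 6 and 7.** Both come from one common intermediate 5 by a single step each: electrophilic bromination at C8 gives 6, and Lewis-acid exchange of the C4 alkoxy group for a hindered arylthio group gives 7. The ortho,ortho-dimethyl substitution on sulfur is chosen to suppress thio-group transfer between fragments.

**Intermediate 5.** The ester bond is cut to alcohol 3 and acid 4. Alcohol 3 comes from 2 by quinone-mediated benzylic C–H oxidation at C4 in the presence of an alcohol, and 2 from (−)-epicatechin 1 by phenol benzylation. The C4 configuration of 3 is irrelevant in the end because the centre is re-ionized.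

**Fragment 10.** It comes from (+)-catechin 8 by phenol benzylation to 9 and bromination at the innate C8 position. The normal regiochemical preference is thus used to block the wrong site.

## Alternatives that were turned down

**Alternative 1: the textbook route.**
- Disconnection: the two ester bonds are cut last and the interflavan bonds one per step.
- Forward key step: 3-OH-free benzyl ethers (from 3, 2 and 10) are coupled in two separate Lewis-acid steps, with a C4 oxidation in between, to the trimeric triol A1. A1 is then esterified twice with 4.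
- Why turned down: A1 has three secondary alcohols, and the two that must be acylated are the hindered ones, each next to a diarylmethine carbon, while the accessible bottom one must stay free. This is the reverse of innate reactivity. It forces protection and deprotection of the bottom 3-OH and a forcing double acylation in a congested trimer. The C4 oxidation would have to be done on an oligomer with several benzylic positions. No participating group backs up the C4 selectivity. The route is about three steps longer.

**Alternative 2: polarity inversion at the 4→6 bond.**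
- Disconnection: C4(middle)–C6(bottom) from a C6 carbanion and a C4 carbonyl.
- Forward key step: bromine–lithium exchange on the 6-bromo catechin derivative A3, addition to flavan-4-one A2, then ionic deoxygenation (Et3SiH/TFA).
- Why turned down: the hydride would enter the planar benzylic cation from the β-face, anti to the 2-aryl and 3-oxygen groups, and leave the aryl group 4α, the wrong epimer. The aryllithium is incompatible with gallate esters, so esterification moves to the end with the same differentiation problem. A3 is not accessible by direct bromination, which goes to C8. The C3–H of A2 is α to the ketone and can epimerize.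

**Alternative 3: regiochemistry by symmetry.**
- Disconnection: the middle C4–aryl bond to an acyclic precursor of the bottom unit, plus the O1–C2 bond of the bottom pyran ring.
- Forward key step: the cation from 11 arylates the seco-catechin A4, whose two free ring positions are equivalent. A Mitsunobu closure through the phenol remote from the new substituent (inversion at the benzylic carbinol) then gives the 6-linked catechin.
- Why turned down: the closure distinguishes two ortho phenols only by steric hindrance. A4 can cyclize under the Lewis acid before it couples, which brings back the C6/C8 problem. A4 costs about four steps (Friedel–Crafts allylation, Sharpless dihydroxylation, protecting-group changes) against one bromination for 10, whose bromine is removed for free.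

Key step: step 8

Remark: α/β refer to the usual flavan drawing (ring A left, O1 up), β towards the viewer. Because bromine and sulfur change CIP priorities, intermediates are described by α/β and SMILES. Compounds 1, 4 and 8 are taken as commercial.

## Route

Step 1
Reactants: 1 (−)-epicatechin
Product: 2 5,7,3',4'-tetra-O-benzyl-(−)-epicatechin
Conditions: BnBr (4.4 equiv), K2CO3, DMF, 0 °C → rt, argon
Reagents that add atoms: benzyl bromide, BrCc1ccccc1
Why: Williamson ether synthesis; K2CO3 deprotonates only the four phenols, so the aliphatic 3-OH stays free, and mild base at low temperature under argon should avoid C2 epimerization and catechol oxidation; no stereocentre is touched.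

Step 2
Reactants: 2 5,7,3',4'-tetra-O-benzyl-(−)-epicatechin
Product: 3 5,7,3',4'-tetra-O-benzyl-4β-(2-ethoxyethoxy)-(−)-epicatechin (2,3-cis, 3,4-trans)
Conditions: DDQ (2 equiv), 2-ethoxyethanol, CH2Cl2, rt
Reagents that add atoms: 2-ethoxyethanol, CCOCCO
Why: DDQ-mediated benzylic C–H oxidation: hydride is abstracted from the C4 methylene, which is ortho and para to the ring A oxygens, and the alcohol should add anti to the α-oriented 2-aryl and 3-OH groups to give the 4β ether; either C4 epimer would serve later because the centre is re-ionized.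

Step 3
Reactants: 3 5,7,3',4'-tetra-O-benzyl-4β-(2-ethoxyethoxy)-(−)-epicatechin; 4 3,4,5-tris(benzyloxy)benzoic acid
Product: 5 5,7,3',4'-tetra-O-benzyl-4β-(2-ethoxyethoxy)-(−)-epicatechin 3-O-(3,4,5-tri-O-benzylgallate)
Conditions: DCC, DMAP (cat.), CH2Cl2, rt
Reagents that add atoms: none
Why: Steglich esterification of the secondary 3-OH under neutral to weakly basic conditions, which should leave the acid-labile benzylic C4 ether and all stereocentres untouched.

Step 4
Reactants: 5 5,7,3',4'-tetra-O-benzyl-4β-(2-ethoxyethoxy)-(−)-epicatechin 3-O-(3,4,5-tri-O-benzylgallate)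
Product: 6 8-bromo-5,7,3',4'-tetra-O-benzyl-4β-(2-ethoxyethoxy)-(−)-epicatechin 3-O-(3,4,5-tri-O-benzylgallate) (top fragment)
Conditions: NBS (1.05 equiv), CH2Cl2, −40 → 0 °C
Reagents that add atoms: N-bromosuccinimide, O=C1CCC(=O)N1Br
Why: Electrophilic aromatic bromination of ring A, the only 1,3,5-trioxygenated ring; C8 (between O1 and 7-OBn) should be preferred over C6, which lies between two benzyloxy groups and is shielded by the C4 substituent. The bromine caps C8 so that 6 can act only as an electrophile.

Step 5
Reactants: 5 5,7,3',4'-tetra-O-benzyl-4β-(2-ethoxyethoxy)-(−)-epicatechin 3-O-(3,4,5-tri-O-benzylgallate)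
Product: 7 5,7,3',4'-tetra-O-benzyl-4β-(2,6-dimethylphenylthio)-(−)-epicatechin 3-O-(3,4,5-tri-O-benzylgallate) (middle fragment)
Conditions: 2,6-dimethylbenzenethiol (3 equiv), BF3·OEt2 (0.3 equiv), CH2Cl2, −78 → −40 °C
Reagents that add atoms: 2,6-dimethylbenzenethiol, Cc1cccc(C)c1S
Why: Lewis-acid SN1 exchange of the C4 ether (thiolysis type): the cation is captured by the 3-O-galloyl carbonyl on the α-face and the thiol opens the dioxolanylium ion at C4 from the β-face, so the thioether should form trans to the ester. Excess thiol should outrun self-arylation at C8, and the product is inert to hard Lewis acids at low temperature.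

Step 6
Reactants: 8 (+)-catechin
Product: 9 5,7,3',4'-tetra-O-benzyl-(+)-catechin
Conditions: BnBr (4.4 equiv), K2CO3, DMF, 0 °C → rt, argon
Reagents that add atoms: benzyl bromide, BrCc1ccccc1
Why: Williamson ether synthesis selective for the four phenols as in step 1; the 3-OH stays free and is never protected in this route.

Step 7
Reactants: 9 5,7,3',4'-tetra-O-benzyl-(+)-catechin
Product: 10 8-bromo-5,7,3',4'-tetra-O-benzyl-(+)-catechin (bottom fragment)
Conditions: NBS (1.0 equiv), CH2Cl2, −78 °C → rt
Reagents that add atoms: N-bromosuccinimide, O=C1CCC(=O)N1Br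
Why: Electrophilic bromination at the innately most reactive C8 of ring A, which leaves C6 as the only free position of that ring for the key step.

Step 8
Reactants: 6 8-bromo-4β-(2-ethoxyethoxy) top fragment; 7 4β-(2,6-dimethylphenylthio) middle fragment; 10 8-bromo-5,7,3',4'-tetra-O-benzyl-(+)-catechin
Product: 12 protected trimer: 8-bromo-tetra-O-benzylepicatechin 3-O-(tri-O-benzylgallate)-(4β→8)-tetra-O-benzylepicatechin 3-O-(tri-O-benzylgallate)-(4β→6)-8-bromo-tetra-O-benzylcatechin, via dimeric 4-thioether 11 (not isolated)
Conditions: 6 (1.0 equiv), 7 (1.05 equiv), BF3·OEt2 (0.5 equiv), 4 Å MS, CH2Cl2, −78 → −40 °C; then 10 (2 equiv), AgBF4 (1.5 equiv), THF, −40 → 0 °C; Et3N quench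
Reagents that add atoms: none
Why: BF3·OEt2 ionizes only the C4–O bond of 6 (the C4–S bond of 7 is inert to a hard Lewis acid at low temperature, and the two ortho methyl groups on sulfur shut down thio-group transfer), and the benzylic cation is captured by the neighbouring 3-O-galloyl carbonyl as a cis-fused 1,3-dioxolan-2-ylium ion on the α-face. C8 of 7, the most nucleophilic free ring position present (C8 of 6 is brominated), opens this ion at C4 from the β-face in a Friedel–Crafts alkylation and gives 11 with the new top C4 centre trans to the ester. AgBF4 then removes the arylthio group of 11 as the thiolate of monovalent silver, and the same participation and opening sequence with C6 of 10, the only free position of its ring A, gives 12. The closest known reaction types are the Lewis-acid coupling of 4-alkoxyflavan-3-ols with flavan-3-ol nucleophiles, the silver-promoted activation of 4-thioflavans, and the orthogonal one-pot glycosylation with ester-participating donors. No ring is closed. Both new stereocentres (top C4 and middle C4) are controlled by the adjacent 3-O-galloyl group and reinforced by the α-oriented 2-aryl group, so a mixture of C4 epimers in 6 or 7 would converge on the same 4β products. The step needs C8-over-C6 selectivity in 7, secured by the two benzyloxy groups flanking C6 and the peri C4 substituent, and chain-length control, secured by the two bromine caps and the hard-then-soft order of activation.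

Step 9
Reactants: 12 protected trimer
Product: 13 (−)-epicatechin 3-O-gallate-(4β→8)-(−)-epicatechin 3-O-gallate-(4β→6)-(+)-catechin (target)
Conditions: H2 (1 atm), Pd(OH)2/C, Et3N (2.5 equiv), THF/MeOH/H2O, rt; filtration under argon, dilute AcOH, lyophilization
Reagents that add atoms: none
Why: Heterogeneous hydrogenolysis should cleave the eighteen benzyl ethers and reduce both aryl C–Br bonds (Et3N takes up HBr) in one operation, while the gallate esters and the interflavan diarylmethine bonds, which carry no leaving group, should survive; no stereocentre is affected.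

## Compound list

1 | (−)-epicatechin, (2R,3R) | O[C@@H]1Cc2c(O)cc(O)cc2O[C@@H]1c1ccc(O)c(O)c1 | starting material

2 | 5,7,3',4'-tetra-O-benzyl-(−)-epicatechin, (2R,3R) | O[C@@H]1Cc2c(OCc3ccccc3)cc(OCc3ccccc3)cc2O[C@@H]1c1ccc(OCc2ccccc2)c(OCc2ccccc2)c1 | intermediate

3 | 5,7,3',4'-tetra-O-benzyl-4β-(2-ethoxyethoxy)-(−)-epicatechin (2,3-cis, 3,4-trans) | O[C@@H]1[C@@H](OCCOCC)c2c(OCc3ccccc3)cc(OCc3ccccc3)cc2O[C@@H]1c1ccc(OCc2ccccc2)c(OCc2ccccc2)c1 | intermediate

4 | 3,4,5-tris(benzyloxy)benzoic acid | OC(=O)c1cc(OCc2ccccc2)c(OCc2ccccc2)c(OCc2ccccc2)c1 | starting material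

5 | 5,7,3',4'-tetra-O-benzyl-4β-(2-ethoxyethoxy)-(−)-epicatechin 3-O-(3,4,5-tri-O-benzylgallate) | O=C(O[C@@H]1[C@@H](OCCOCC)c2c(OCc3ccccc3)cc(OCc3ccccc3)cc2O[C@@H]1c1ccc(OCc2ccccc2)c(OCc2ccccc2)c1)c1cc(OCc2ccccc2)c(OCc2ccccc2)c(OCc2ccccc2)c1 | intermediate

6 | 8-bromo derivative of 5 (top fragment; 2-aryl α, 3-O-galloyl α, 4-alkoxy β) | O=C(O[C@@H]1[C@@H](OCCOCC)c2c(OCc3ccccc3)cc(OCc3ccccc3)c(Br)c2O[C@@H]1c1ccc(OCc2ccccc2)c(OCc2ccccc2)c1)c1cc(OCc2ccccc2)c(OCc2ccccc2)c(OCc2ccccc2)c1 | intermediate

7 | 5,7,3',4'-tetra-O-benzyl-4β-(2,6-dimethylphenylthio)-(−)-epicatechin 3-O-(3,4,5-tri-O-benzylgallate) (middle fragment; 2,3-cis, 3,4-trans) | O=C(O[C@@H]1[C@@H](Sc2c(C)cccc2C)c2c(OCc3ccccc3)cc(OCc3ccccc3)cc2O[C@@H]1c1ccc(OCc2ccccc2)c(OCc2ccccc2)c1)c1cc(OCc2ccccc2)c(OCc2ccccc2)c(OCc2ccccc2)c1 | intermediate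

8 | (+)-catechin, (2R,3S) | O[C@H]1Cc2c(O)cc(O)cc2O[C@@H]1c1ccc(O)c(O)c1 | starting material

9 | 5,7,3',4'-tetra-O-benzyl-(+)-catechin, (2R,3S) | O[C@H]1Cc2c(OCc3ccccc3)cc(OCc3ccccc3)cc2O[C@@H]1c1ccc(OCc2ccccc2)c(OCc2ccccc2)c1 | intermediate

10 | 8-bromo-5,7,3',4'-tetra-O-benzyl-(+)-catechin (bottom fragment; 2,3-trans) | O[C@H]1Cc2c(OCc3ccccc3)cc(OCc3ccccc3)c(Br)c2O[C@@H]1c1ccc(OCc2ccccc2)c(OCc2ccccc2)c1 | intermediate

11 | dimeric 4-thioether: top unit of 6 bonded 4β→8 to the unit of 7, middle C4 still carrying the β-(2,6-dimethylphenylthio) group | O=C(O[C@@H]1[C@@H](c2c(OCc4ccccc4)cc(OCc4ccccc4)c3c2O[C@H](c2ccc(OCc4ccccc4)c(OCc4ccccc4)c2)[C@H](OC(=O)c2cc(OCc4ccccc4)c(OCc4ccccc4)c(OCc4ccccc4)c2)[C@H]3Sc2c(C)cccc2C)c2c(OCc3ccccc3)cc(OCc3ccccc3)c(Br)c2O[C@@H]1c1ccc(OCc2ccccc2)c(OCc2ccccc2)c1)c1cc(OCc2ccccc2)c(OCc2ccccc2)c(OCc2ccccc2)c1 | intermediate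

12 | protected trimer: octadeca-O-benzyl derivative of 13 with bromine at C8 of the top and bottom units (both interflavan bonds β, bottom 3-OH free) | O=C(O[C@@H]1[C@@H](c2c(OCc4ccccc4)cc(OCc4ccccc4)c3c2O[C@H](c2ccc(OCc4ccccc4)c(OCc4ccccc4)c2)[C@H](OC(=O)c2cc(OCc4ccccc4)c(OCc4ccccc4)c(OCc4ccccc4)c2)[C@H]3c2c(OCc4ccccc4)c(Br)c3c(c2OCc4ccccc4)C[C@H](O)[C@@H](c2ccc(OCc4ccccc4)c(OCc4ccccc4)c2)O3)c2c(OCc3ccccc3)cc(OCc3ccccc3)c(Br)c2O[C@@H]1c1ccc(OCc2ccccc2)c(OCc2ccccc2)c1)c1cc(OCc2ccccc2)c(OCc2ccccc2)c(OCc2ccccc2)c1 | intermediate

13 | (−)-epicatechin 3-O-gallate-(4β→8)-(−)-epicatechin 3-O-gallate-(4β→6)-(+)-catechin; top (2R,3R,4R), middle (2R,3R,4S), bottom (2R,3S) | O=C(O[C@@H]1[C@@H](c2c(O)cc(O)c3c2O[C@H](c2ccc(O)c(O)c2)[C@H](OC(=O)c2cc(O)c(O)c(O)c2)[C@H]3c2c(O)cc3c(c2O)C[C@H](O)[C@@H](c2ccc(O)c(O)c2)O3)c2c(O)cc(O)cc2O[C@@H]1c1ccc(O)c(O)c1)c1cc(O)c(O)c(O)c1 | target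

## Step count and least certain steps

Total step count: 9. Longest linear sequence: 6 steps (1, 2, 3, 4 or 5, 8, 9).

**Step 8 (key step).**
- What may go wrong: loss of orthogonality, that is partial ionization of the C–S bond of 7 or 11 by the boron Lewis acid, or thio-group transfer, which lets the middle unit react as an electrophile too early and leads to oligomerization. In the second stage, slow attack at the hindered C6 of 10 may lose to self-arylation of the dimeric cation at the remaining free C6 positions, or to acid-mediated cleavage and scrambling of the first interflavan bond.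
- Fallback: a bottom-up, stepwise assembly with isolation and hard activation only, which needs no sulfur. It sets out from 5 and 10: slow addition of 5 to a threefold excess of 10 with TMSOTf in CH2Cl2 at −78 °C should give the 4β→6 dimer F1, whose only reactive free ring A position is the middle C8. Coupling of F1 with 6 under TMSOTf then comes back to the route at 12.

**Step 5.**
- What may go wrong: the ester-disarmed substrate ionizes slowly, so self-arylation (C8 of one molecule attacking the cation of another) or incomplete exchange may compete with thiol capture.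
- Fallback: form the C–S bond on the more easily ionized free alcohol, where facial selectivity rests on the two α substituents instead of participation. It sets out from 3: BF3·OEt2 and 2,6-dimethylbenzenethiol should give the thio alcohol F2, and Steglich esterification of F2 with 4 comes back at 7.

**Step 4.**
- What may go wrong: over-bromination at C6, or ionization of the C4 ether by adventitious HBr.
- Fallback: cap before the sensitive C4 ether exists. It sets out from 2: bromination with NBS to the 8-bromide F3, DDQ oxidation in the presence of 2-ethoxyethanol to the alcohol F4, and Steglich esterification with 4, coming back at 6.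

**Step 9.**
- What may go wrong: incomplete hydrogenolysis of eighteen ethers in a crowded molecule, catalyst poisoning by traces of sulfur or silver from step 8, incomplete debromination, or base-promoted air oxidation during work-up.
- Fallback: separate the two reductions. It sets out from 12: radical debromination with Bu3SnH/AIBN in toluene at 80 °C to the bromine-free ether F5, then base-free hydrogenolysis over Pd(OH)2/C in THF/MeOH/H2O, coming back at 13.

## Further compounds

F1 | step 8 | tetra-O-benzylepicatechin 3-O-(tri-O-benzylgallate)-(4β→6)-8-bromo-tetra-O-benzylcatechin (middle–bottom dimer, middle C8 free) | O=C(O[C@@H]1[C@@H](c2c(OCc4ccccc4)c(Br)c3c(c2OCc4ccccc4)C[C@H](O)[C@@H](c2ccc(OCc4ccccc4)c(OCc4ccccc4)c2)O3)c2c(OCc3ccccc3)cc(OCc3ccccc3)cc2O[C@@H]1c1ccc(OCc2ccccc2)c(OCc2ccccc2)c1)c1cc(OCc2ccccc2)c(OCc2ccccc2)c(OCc2ccccc2)c1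

F2 | step 5 | 5,7,3',4'-tetra-O-benzyl-4β-(2,6-dimethylphenylthio)-(−)-epicatechin (free 3-OH) | O[C@@H]1[C@@H](Sc2c(C)cccc2C)c2c(OCc3ccccc3)cc(OCc3ccccc3)cc2O[C@@H]1c1ccc(OCc2ccccc2)c(OCc2ccccc2)c1

F3 | step 4 | 8-bromo-5,7,3',4'-tetra-O-benzyl-(−)-epicatechin | O[C@@H]1Cc2c(OCc3ccccc3)cc(OCc3ccccc3)c(Br)c2O[C@@H]1c1ccc(OCc2ccccc2)c(OCc2ccccc2)c1

F4 | step 4 | 8-bromo-5,7,3',4'-tetra-O-benzyl-4β-(2-ethoxyethoxy)-(−)-epicatechin | O[C@@H]1[C@@H](OCCOCC)c2c(OCc3ccccc3)cc(OCc3ccccc3)c(Br)c2O[C@@H]1c1ccc(OCc2ccccc2)c(OCc2ccccc2)c1

F5 | step 9 | bromine-free octadeca-O-benzyl ether of 13 | O=C(O[C@@H]1[C@@H](c2c(OCc4ccccc4)cc(OCc4ccccc4)c3c2O[C@H](c2ccc(OCc4ccccc4)c(OCc4ccccc4)c2)[C@H](OC(=O)c2cc(OCc4ccccc4)c(OCc4ccccc4)c(OCc4ccccc4)c2)[C@H]3c2c(OCc4ccccc4)cc3c(c2OCc4ccccc4)C[C@H](O)[C@@H](c2ccc(OCc4ccccc4)c(OCc4ccccc4)c2)O3)c2c(OCc3ccccc3)cc(OCc3ccccc3)cc2O[C@@H]1c1ccc(OCc2ccccc2)c(OCc2ccccc2)c1)c1cc(OCc2ccccc2)c(OCc2ccccc2)c(OCc2ccccc2)c1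

A1 | alternative 1 | tetra-O-benzylepicatechin-(4β→8)-tetra-O-benzylepicatechin-(4β→6)-8-bromo-tetra-O-benzylcatechin (triol, three free 3-OH) | O[C@@H]1[C@@H](c2c(OCc4ccccc4)cc(OCc4ccccc4)c3c2O[C@H](c2ccc(OCc4ccccc4)c(OCc4ccccc4)c2)[C@H](O)[C@H]3c2c(OCc4ccccc4)c(Br)c3c(c2OCc4ccccc4)C[C@H](O)[C@@H](c2ccc(OCc4ccccc4)c(OCc4ccccc4)c2)O3)c2c(OCc3ccccc3)cc(OCc3ccccc3)cc2O[C@@H]1c1ccc(OCc2ccccc2)c(OCc2ccccc2)c1

A2 | alternative 2 | 5,7,3',4'-tetra-O-benzyl-3-O-(tert-butyldimethylsilyl)-(−)-epicatechin-4-one (2,3-cis) | O=C1[C@@H](O[Si](C)(C)C(C)(C)C)[C@@H](c2ccc(OCc3ccccc3)c(OCc3ccccc3)c2)Oc2cc(OCc3ccccc3)cc(OCc3ccccc3)c12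

A3 | alternative 2 | 6-bromo-5,7,3',4'-tetra-O-benzyl-3-O-(tert-butyldimethylsilyl)-(+)-catechin | CC(C)(C)[Si](C)(C)O[C@H]1Cc2c(OCc3ccccc3)c(Br)c(OCc3ccccc3)cc2O[C@@H]1c1ccc(OCc2ccccc2)c(OCc2ccccc2)c1

A4 | alternative 3 | (1S,2S)-1-[3,4-bis(benzyloxy)phenyl]-3-[4-(benzyloxy)-2,6-dihydroxyphenyl]propane-1,2-diol (seco-catechin) | O[C@@H](c1ccc(OCc2ccccc2)c(OCc2ccccc2)c1)[C@@H](O)Cc1c(O)cc(OCc2ccccc2)cc1O
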